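The readings come from a simulation with made-up constants, noise included.

Time is what the noon flask at 90 °C shows, so I follow it stage by stage, and then ask what its pace means for the flasks below.

common to all: gas 0.097 mM (held)
- noon: substrate 2.2 mM; temperature 90 °C; run made earlier
- Thursday's: substrate 2.0 mM; temperature 90 °C; time 5.0 min
- Wednesday's: substrate 2.0 mM; temperature 70 °C; time 5.0 min
- Tuesday's: substrate 2.0 mM; temperature 75 °C; time 5.0 min
- Friday's: substrate 1.2 mM; temperature 105 °C; time 5.0 min
- Monday's: substrate 6.0 mM; temperature 110 °C; time 5.0 min

noon run (percent of the substrate charged)

| time / min | target / % | substrate / % |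
|---|---|---|
| 0.417 | 0 | 1.2 |
| 1.00 | 2.9 | 1.2 |
| 2.00 | 8.2 | 0.9 |
| 3.00 | 12.2 | 0 |

(scatter of a reading: 0.5 percentage points)

- all flasks from highest to lowest amount of target, in percent of the substrate charged, at 5.0 min (Thursday's / Wednesday's / Tuesday's / Friday's / Monday's)
- the amount of target, in percent of the substrate charged of the flask you put first, at 5.0 min
- the amount of target, in percent of the substrate charged of the flask you put last, at 5.0 min

- at the start none of the gas is in solution
- the earlier runs do not show what temperature does; that part of a forecast is a guess

In the first instants the step from the substrate is fast: by 0.417 min the substrate reads 1.2% and the target 0%, so an unseen pool holds nearly all of the charge. In the middle the target gains 5.3 percentage points and then 4 points in two successive minutes; with a scatter of 0.5 points on each reading I take that as one straight line.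

What is about to matter is the gas. By 3.00 min the noon flask has made 0.268 mM of target, more than the 0.097 mM of gas the solution can hold at once. If each target uses up gas, which is my assumption, the gas must be fed in as the run goes. A feed has a pace in mM per minute, not in percent of the charge, so I assume that a change of charge leaves that pace as it is. I therefore carry the feed, the amount of target made per minute in mM, read from the noon line as 0.102 mM min⁻¹. The same line starts after a lag of 0.376 min.

For the end, Thursday's smaller charge is a small correction: the same feed gives it 23.7% at 5.0 min, and its pool would take 19.6 min to empty, longer than the run. With the noon feed unchanged, which is my assumption, Friday's 1.2 mM would read 39.3%, before the unknown effect of 105 °C.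

The forecast, which is a separate judgement, gives the order Friday's > Monday's > Thursday's > Tuesday's > Wednesday's, with 43% for the first flask (range 27% to 65%) and 7% for the last (3% to 15%). Its ground for the lead is Monday's gas supply: “Its percentage is therefore capped, and Friday's likely leads”.

The flasks come out in the order Friday's > Monday's > Thursday's > Tuesday's > Wednesday's, with Friday's at 88.0%, above the forecast's range, and Wednesday's at 3.60%.

    substrate → open intermediate (k = 0.155 s⁻¹, Ea = 91.0 kJ mol⁻¹)
    partner → second intermediate (k = 0.0204 s⁻¹, Ea = 100 kJ mol⁻¹)
    open intermediate + second intermediate → target (k = 42.1 L mol⁻¹ s⁻¹, Ea = 57.0 kJ mol⁻¹)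
    2 second intermediate → homo product (k = 28.1 L mol⁻¹ s⁻¹, Ea = 62.0 kJ mol⁻¹)
    gas ⇌ partner, rate k5*(csat - [partner]) (kL = 0.162 s⁻¹)
    (constants at 90 °C)

At 5.00 min Friday's flask still holds 12.0% as open intermediate. Reckoned after the noon lag, Friday's feed comes to 0.228 mM min⁻¹, twice the noon feed. Wednesday's feed, reckoned the same way, is 0.0156 mM min⁻¹. Held to 50.0 min, that pace gives Wednesday's flask 38.7%, and the flask stands there at 41.0% of target.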